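(The earlier runs and the new flask were computed with constants of no real substance; the scatter is artificial.)

At early times the beta run at 15 °C reaches 11.0% of product after 1.00 min, while the eta run at −12 °C needs 12.0 min to reach 14.4%.

| flask | substrate | coupling partner | capture agent | free catalyst | temperature | remark | time |
|---|---|---|---|---|---|---|---|
| eta | 1 M | 0.60 M | 0.050 M | 9.5 mM | −12 °C | run made earlier |  |
| beta | 1 M | 0.60 M | 0.075 M | 9.5 mM | 15 °C | run made earlier |  |
| Monday's | 1.0 M | 0.600 M | 0.100 M | 9.5 mM | −25 °C |  | 25 min |
| Tuesday's | 1.0 M | 0.600 M | 0.100 M | 9.5 mM | 0 °C |  | 25 min |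
| Thursday's | 1.0 M | 0.600 M | 0.100 M | 9.5 mM | 25 °C |  | 25 min |

| eta: time / min | eta: product / % | beta: time / min | beta: product / % |
|---|---|---|---|
| 2.00 | 2.7 | 0.200 | 2.1 |
| 4.00 | 4.8 | 0.500 | 5.7 |
| 5.00 | 7.4 | 1.00 | 11.0 |
| 8.00 | 11.3 | 1.33 | 14.0 |
| 10.0 | 11.9 | 2.00 | 20.2 |
| 12.0 | 14.4 | 3.00 | 27.4 |

(standard deviation of a reading: 0.5 percentage points)

1. the flask that comes out highest in amount of product, in percent of the substrate charged, or "all alike" when all lie within 1.5 percentage points (Monday's / Tuesday's / Thursday's / all alike)
2. product at the end, in percent of the substrate charged, Monday's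
3. product at the end, in percent of the substrate charged, Tuesday's
4. product at the end, in percent of the substrate charged, Thursday's

- the analysis behind the earlier runs scatters by 0.5 percentage points, standard deviation

If one coupling partner goes into each product, coupling partner is the limiting reagent, and the ceiling is 60.0% of the substrate charged. Read as a first-order loss of coupling partner, the last beta reading gives 0.203 min⁻¹ and the last eta reading 0.0229 min⁻¹. Together these readings give an apparent activation energy of 50.6 kJ mol⁻¹. The partner time τ is the reciprocal of that constant at a flask's temperature, and the count N is the time given divided by τ. Product then follows the ceiling times one minus exp(−N). My own reckoning gives this table: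

| flask | τ | N | product |
|---|---|---|---|
| Monday's | 148 min | 0.169 | 9.30% |
| Tuesday's | 15.7 min | 1.59 | 47.8% |
| Thursday's | 2.42 min | 10.3 | 60.0% |

Monday's row has N below one, so that flask stays on the early, nearly straight stretch of its curve. Tuesday's row has N above one, so that flask is on the bend. Thursday's row has τ far shorter than the time given, so that flask is reckoned to stand at the ceiling. In this table Thursday's leads Tuesday's by 12 percentage points, against a margin of 1.5 points. The weak point is the capture agent, charged at 0.100 M against 0.050 M and 0.075 M in the earlier runs.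

The forecast names Thursday's, with 9%, 46% and 59%, a little below my table on its own grounds: “I shade the estimates slightly downward and keep the ranges wide”.

The flasks give 8.97%, 47.6% and 59.8%, and Thursday's is highest.

    coupling partner + free catalyst ⇌ catalyst intermediate A (K = 16.0 L mol⁻¹, k = 2.30 L mol⁻¹ s⁻¹, Ea = 57.0 kJ mol⁻¹, ΔH = −32.0 kJ mol⁻¹)
    substrate + catalyst intermediate A ⇌ catalyst intermediate B (K = 0.160 L mol⁻¹, k = 0.770 L mol⁻¹ s⁻¹, Ea = 46.0 kJ mol⁻¹, ΔH = −16.0 kJ mol⁻¹)
    catalyst intermediate B → free catalyst + product (k = 30.0 s⁻¹, Ea = 52.0 kJ mol⁻¹)
    catalyst intermediate B + capture agent → trapped intermediate (k = 1.20 L mol⁻¹ s⁻¹, Ea = 39.0 kJ mol⁻¹)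
    free catalyst → spent catalyst (k = 1.20 × 10⁻⁵ s⁻¹, Ea = 89.0 kJ mol⁻¹)
    (constants at 25 °C)

Thursday's has come to rest in product: coupling partner stands at 0% after 25.0 min, and product stands at 59.8% after 250 min, while spent catalyst climbs from 1.21% of the catalyst charged after 25.0 min to 12.3% after 250 min. Tuesday's has not, with 20% of its coupling partner left after 25.0 min, and it reaches 59.6% after 250 min. Monday's is far from rest: ten times the time makes N 1.69, which reckons to 48.9%, and the flask comes out lower, at 43.6%.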